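**Plan**

- Cuts: the O6 vanillate, the O2 acetate and the oxirane oxygen go first. Ring B (cycloheptane) is then cut at C5–C6 and C8–C9. Ring A (cyclopentane) finally loses the C4–isopropyl, C1–methyl and C1–allyl bonds, back to silyloxycyclopentenone 1.
- Enabling feature: C6 is an aldol carbinol, β to C4 (a ketone in the precursor) through C5. C8=C9, the olefin under the oxirane, is homoallylic to O6. The C6–C7–C8(CH3) triad is therefore the CHO, α-CH2 and isopropenyl carbon of 3-methylbut-3-enal, which can be joined to the C5 enolate and to the C1 allyl group of ring A.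
- Forward: ring A is bought as 1. Two copper-mediated conjugate additions build quaternary C1. A one-flask aldol / ring-closing metathesis then closes ring B. Isopropyl addition, C6 oxidation and directed reduction, epoxidation, esterification, acetylation and debenzylation finish the route.
- Stereochemistry: C2 comes from (S)-1. C1 is set by methyl addition anti to O2, C5 by aldol attack anti to the α allyl/silyloxy face, C4 by addition anti to C5–C6 and the angular methyl, C6 by hydride delivery from O4, and C8/C9 by O6-directed epoxidation.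

Key step: step 5

Remark: daucane locants are used throughout (C1 quaternary ring-fusion carbon, C2 acetoxy carbon, C4 isopropyl carbinol, C5 ring-fusion CH, C6 ester carbinol, C8/C9 oxirane). β is the face of the C1 methyl group. The target is (1R,2S,4R,5S,6S,8R,9S). Compounds 1, 6 and 17 are taken as commercially available.

**Step 1**
Reactants: 1 (S)-4-[(tert-butyldimethylsilyl)oxy]cyclopent-2-en-1-one
Product: 3 (3S,4S)-3-allyl-4-[(tert-butyldimethylsilyl)oxy]-1-[(trimethylsilyl)oxy]cyclopent-1-ene, via bromomagnesium enolate 2 (not isolated)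
Conditions: allylMgBr, CuBr·SMe2, TMSCl, THF, −78 °C
Reagents that add atoms: allylmagnesium bromide C=CC[Mg]Br; chlorotrimethylsilane C[Si](C)(C)Cl
Why: Copper-mediated conjugate allylation with chlorosilane trapping should place the allyl group on C1 anti to the C2 silyloxy group and fix the enolate as the regiodefined silyl enol ether; the C1 stereocenter formed here is erased in step 2.

**Step 2**
Reactants: 3 (3S,4S)-3-allyl-4-[(tert-butyldimethylsilyl)oxy]-1-[(trimethylsilyl)oxy]cyclopent-1-ene
Product: 4 (S)-3-allyl-4-[(tert-butyldimethylsilyl)oxy]cyclopent-2-en-1-one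
Conditions: Pd(OAc)2, MeCN, 23 °C
Reagents that add atoms: none
Why: Saegusa–Ito oxidation (palladation of the silyl enol ether, then β-hydride elimination of the C1 hydrogen) should return the enone with the allyl group now on the β-carbon C1 and leave the C2 stereocenter untouched.

**Step 3**
Reactants: 4 (S)-3-allyl-4-[(tert-butyldimethylsilyl)oxy]cyclopent-2-en-1-one
Product: 5 (3R,4S)-3-allyl-4-[(tert-butyldimethylsilyl)oxy]-3-methyl-1-[(trimethylsilyl)oxy]cyclopent-1-ene
Conditions: Me2CuLi (MeLi, CuI), TMSCl (present from the start), THF, −78 °C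
Reagents that add atoms: lithium dimethylcuprate [Li+].C[Cu-]C; chlorotrimethylsilane C[Si](C)(C)Cl
Why: Chlorosilane-accelerated conjugate addition of the Gilman cuprate should deliver methyl to C1 anti to the adjacent C2 silyloxy group (methyl β, allyl α), and because the chlorosilane silylates the cuprate–enone adduct as it forms, the regiodefined C4/C5 silyl enol ether is obtained directly without a free enolate that could equilibrate.

**Step 4**
Reactants: 6 3-methylbut-3-en-1-ol
Product: 7 3-methylbut-3-enal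
Conditions: Dess–Martin periodinane, CH2Cl2, 0 to 23 °C (used at once as a solution)
Reagents that add atoms: none
Why: Dess–Martin oxidation of the primary alcohol should stop at the β,γ-unsaturated aldehyde under non-basic conditions that do not move the olefin into conjugation.

**Step 5**
Reactants: 5 (3R,4S)-3-allyl-4-[(tert-butyldimethylsilyl)oxy]-3-methyl-1-[(trimethylsilyl)oxy]cyclopent-1-ene; 7 3-methylbut-3-enal
Product: 11 (3S,3aR,8aS)-3-[(tert-butyldimethylsilyl)oxy]-3a,6-dimethyl-8-[(trimethylsilyl)oxy]-3,3a,4,7,8,8a-hexahydroazulen-1(2H)-one (daucane C4 ketone; trans-fused; C6 epimers), via lithium enolate 8 (not isolated), via lithium aldolate 9 (not isolated), via aldol silyl ether diene 10 (not isolated)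
Conditions: MeLi, THF, 0 °C; 7, −78 °C; TMSCl, −78 to 23 °C; then PhMe added, second-generation Hoveyda–Grubbs catalyst (5 mol %), 60 °C (one flask)
Reagents that add atoms: chlorotrimethylsilane C[Si](C)(C)Cl
Why: Methyllithium cleaves the O–Si bond of 5 to the regiodefined lithium enolate 8, which adds to aldehyde 7 in an aldol reaction through a closed six-membered chair (forms C5–C6); the alkoxide is capped in the flask as silyl ether 10, and the ruthenium alkylidene then joins the allyl and methallyl olefins by ring-closing metathesis (forms C8=C9) with loss of ethylene. The closest known reaction type is the telescoped aldol / ring-closing-metathesis annulation of α-allyl ketone enolates with unsaturated aldehydes, here a (4+3) union of the C9–C10–C1–C5 arc of ring A with the C6–C7–C8 unit. Ring B closes as a seven-membered carbocycle by metathesis between the monosubstituted olefin (where the catalyst loads) and the 1,1-disubstituted olefin, a closure that can only give the endocyclic cis trisubstituted alkene. C5 is set under substrate control: the aldehyde should reach the enolate on the β face, anti to the α allyl group on C1 and the α silyloxy group on C2, so that H5 becomes α and the ring fusion trans; C6 is not controlled and both epimers are carried on, because C6 is erased in step 7 and reset in step 8. The step needs C–C bond formation faster than proton transfer from the acidic α-CH2 of 7 (preformed enolate, −78 °C, no amine base), regiochemical integrity of the enolate (secured by the silyl enol ether of step 3) and a catalyst that tolerates lithium salts and silyl ethers (the chelated isopropoxybenzylidene complex).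

**Step 6**
Reactants: 11 (3S,3aR,8aS)-3-[(tert-butyldimethylsilyl)oxy]-3a,6-dimethyl-8-[(trimethylsilyl)oxy]-3,3a,4,7,8,8a-hexahydroazulen-1(2H)-one
Product: 13 (1R,2S,4R,5S)-2-[(tert-butyldimethylsilyl)oxy]dauc-8-ene-4,6-diol (4β-OH; C6 epimers), via O6-silylated carbinol 12 (not isolated)
Conditions: i-PrMgCl, CeCl3, THF, −78 to 0 °C; then 1 M HCl, 23 °C
Reagents that add atoms: isopropylmagnesium chloride CC(C)[Mg]Cl
Why: Organocerium 1,2-addition to the hindered, enolizable C4 ketone should occur on the α face, anti to the β-oriented C5–C6 bond and the β angular methyl, giving the 4β-carbinol; dilute acid then cleaves the trimethylsilyl ether.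

**Step 7**
Reactants: 13 (1R,2S,4R,5S)-2-[(tert-butyldimethylsilyl)oxy]dauc-8-ene-4,6-diol
Product: 14 (1R,2S,4R,5R)-2-[(tert-butyldimethylsilyl)oxy]-4-hydroxydauc-8-en-6-one
Conditions: Dess–Martin periodinane, CH2Cl2, 23 °C
Reagents that add atoms: none
Why: Dess–Martin oxidation of the secondary C6 alcohol (the tertiary C4 alcohol cannot react) should converge both C6 epimers on one β-hydroxy ketone under neutral conditions that avoid retro-aldol cleavage and olefin migration.

**Step 8**
Reactants: 14 (1R,2S,4R,5R)-2-[(tert-butyldimethylsilyl)oxy]-4-hydroxydauc-8-en-6-one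
Product: 15 (1R,2S,4R,5S,6S)-2-[(tert-butyldimethylsilyl)oxy]dauc-8-ene-4,6-diol (4β,6α)
Conditions: Me4NBH(OAc)3, MeCN–AcOH, −30 °C
Reagents that add atoms: none
Why: Evans–Saksena hydroxyl-directed reduction (the C4 alkoxy-acetoxyborohydride delivers hydride internally through a six-membered chair) should add hydrogen to the β face of C6 and give the 1,3-anti diol, that is the 6α-alcohol.

**Step 9**
Reactants: 15 (1R,2S,4R,5S,6S)-2-[(tert-butyldimethylsilyl)oxy]dauc-8-ene-4,6-diol
Product: 16 (1R,2S,4R,5S,6S,8R,9S)-2-[(tert-butyldimethylsilyl)oxy]-8,9-epoxydaucane-4,6-diol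
Conditions: VO(acac)2 (cat.), t-BuOOH, CH2Cl2, 0 to 23 °C
Reagents that add atoms: tert-butyl hydroperoxide CC(C)(C)OO
Why: Vanadium-catalysed hydroxyl-directed epoxidation of the homoallylic alcohol should deliver oxygen to C8=C9 on the α face, syn to O6 and anti to the β angular methyl, which sets C8 and C9.

**Step 10**
Reactants: 16 (1R,2S,4R,5S,6S,8R,9S)-2-[(tert-butyldimethylsilyl)oxy]-8,9-epoxydaucane-4,6-diol; 17 4-(benzyloxy)-3-methoxybenzoic acid
Product: 18 (1R,2S,4R,5S,6S,8R,9S)-2-[(tert-butyldimethylsilyl)oxy]-8,9-epoxy-4-hydroxydaucan-6-yl 4-(benzyloxy)-3-methoxybenzoate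
Conditions: EDC·HCl, DMAP, CH2Cl2, 23 °C
Reagents that add atoms: none
Why: Steglich esterification (carbodiimide activation, acyl transfer by DMAP) should acylate the only accessible hydroxyl, the secondary C6 alcohol, without touching the oxirane or the tertiary alcohol.

**Step 11**
Reactants: 18 (1R,2S,4R,5S,6S,8R,9S)-2-[(tert-butyldimethylsilyl)oxy]-8,9-epoxy-4-hydroxydaucan-6-yl 4-(benzyloxy)-3-methoxybenzoate
Product: 19 (1R,2S,4R,5S,6S,8R,9S)-8,9-epoxy-2,4-dihydroxydaucan-6-yl 4-(benzyloxy)-3-methoxybenzoate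
Conditions: TBAF, AcOH, THF, 23 °C
Reagents that add atoms: none
Why: Fluoride-mediated desilylation buffered with acetic acid should free the C2 alcohol while keeping the medium neither basic (ester intact) nor strongly acidic (oxirane intact).

**Step 12**
Reactants: 19 (1R,2S,4R,5S,6S,8R,9S)-8,9-epoxy-2,4-dihydroxydaucan-6-yl 4-(benzyloxy)-3-methoxybenzoate
Product: 20 (1R,2S,4R,5S,6S,8R,9S)-2-acetoxy-8,9-epoxy-4-hydroxydaucan-6-yl 4-(benzyloxy)-3-methoxybenzoate
Conditions: Ac2O, DMAP (cat.), pyridine, CH2Cl2, 0 °C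
Reagents that add atoms: acetic anhydride CC(=O)OC(C)=O
Why: DMAP-catalysed acylation should acetylate only the secondary C2 alcohol, the tertiary C4 alcohol being too hindered and the phenol still benzylated.

**Step 13**
Reactants: 20 (1R,2S,4R,5S,6S,8R,9S)-2-acetoxy-8,9-epoxy-4-hydroxydaucan-6-yl 4-(benzyloxy)-3-methoxybenzoate
Product: 21 (1R,2S,4R,5S,6S,8R,9S)-2-acetoxy-8,9-epoxy-4-hydroxydaucan-6-yl 4-hydroxy-3-methoxybenzoate (CNP0241679.3)
Conditions: H2 (1 atm), Pd/C, EtOAc, 23 °C
Reagents that add atoms: none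
Why: Hydrogenolysis of the benzyl aryl ether over palladium should release the phenol under neutral conditions that spare the trisubstituted oxirane and both esters.

**Compound list**

1 | (S)-4-[(tert-butyldimethylsilyl)oxy]cyclopent-2-en-1-one | O=C1C=C[C@@H](O[Si](C)(C)C(C)(C)C)C1 | starting material
2 | bromomagnesium (3S,4S)-3-allyl-4-[(tert-butyldimethylsilyl)oxy]cyclopent-1-en-1-olate (bromomagnesium enolate) | C=CC[C@H]1C=C(O[Mg]Br)C[C@@H]1O[Si](C)(C)C(C)(C)C | intermediate (not isolated)
3 | (3S,4S)-3-allyl-4-[(tert-butyldimethylsilyl)oxy]-1-[(trimethylsilyl)oxy]cyclopent-1-ene | C=CC[C@H]1C=C(O[Si](C)(C)C)C[C@@H]1O[Si](C)(C)C(C)(C)C | intermediate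
4 | (S)-3-allyl-4-[(tert-butyldimethylsilyl)oxy]cyclopent-2-en-1-one | C=CCC1=CC(=O)C[C@@H]1O[Si](C)(C)C(C)(C)C | intermediate
5 | (3R,4S)-3-allyl-4-[(tert-butyldimethylsilyl)oxy]-3-methyl-1-[(trimethylsilyl)oxy]cyclopent-1-ene | C[C@]1(CC=C)[C@@H](O[Si](C)(C)C(C)(C)C)CC(O[Si](C)(C)C)=C1 | intermediate
6 | 3-methylbut-3-en-1-ol | CC(=C)CCO | starting material
7 | 3-methylbut-3-enal | CC(=C)CC=O | intermediate
8 | lithium (3R,4S)-3-allyl-4-[(tert-butyldimethylsilyl)oxy]-3-methylcyclopent-1-en-1-olate (lithium enolate) | C[C@]1(CC=C)[C@@H](O[Si](C)(C)C(C)(C)C)CC(O[Li])=C1 | intermediate (not isolated)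
9 | lithium aldolate of (2S,3R,4S)-3-allyl-4-[(tert-butyldimethylsilyl)oxy]-2-(1-hydroxy-3-methylbut-3-enyl)-3-methylcyclopentan-1-one (carbinol epimers) | C[C@]1(CC=C)[C@@H](O[Si](C)(C)C(C)(C)C)CC(=O)[C@@H]1C(O[Li])CC(C)=C | intermediate (not isolated)
10 | (2S,3R,4S)-3-allyl-4-[(tert-butyldimethylsilyl)oxy]-3-methyl-2-{3-methyl-1-[(trimethylsilyl)oxy]but-3-enyl}cyclopentan-1-one (aldol silyl ether diene; carbinol epimers) | C[C@]1(CC=C)[C@@H](O[Si](C)(C)C(C)(C)C)CC(=O)[C@@H]1C(O[Si](C)(C)C)CC(C)=C | intermediate (not isolated)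
11 | (3S,3aR,8aS)-3-[(tert-butyldimethylsilyl)oxy]-3a,6-dimethyl-8-[(trimethylsilyl)oxy]-3,3a,4,7,8,8a-hexahydroazulen-1(2H)-one (daucane C4 ketone with O2 and O6 silyl ethers; trans-fused, H5 α, C1 methyl β; C6 epimers) | C[Si](C)(C)OC2CC(C)=CC[C@@]3(C)[C@@H](O[Si](C)(C)C(C)(C)C)CC(=O)[C@H]23 | intermediate
12 | (1R,2S,4R,5S)-2-[(tert-butyldimethylsilyl)oxy]-6-[(trimethylsilyl)oxy]dauc-8-en-4-ol (O6-silylated carbinol; C6 epimers) | C[Si](C)(C)OC2CC(C)=CC[C@@]3(C)[C@@H](O[Si](C)(C)C(C)(C)C)C[C@@](O)(C(C)C)[C@H]23 | intermediate (not isolated)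
13 | (1R,2S,4R,5S)-2-[(tert-butyldimethylsilyl)oxy]dauc-8-ene-4,6-diol (4β-OH; C6 epimers) | OC2CC(C)=CC[C@@]3(C)[C@@H](O[Si](C)(C)C(C)(C)C)C[C@@](O)(C(C)C)[C@H]23 | intermediate
14 | (1R,2S,4R,5R)-2-[(tert-butyldimethylsilyl)oxy]-4-hydroxydauc-8-en-6-one | O=C2CC(C)=CC[C@@]3(C)[C@@H](O[Si](C)(C)C(C)(C)C)C[C@@](O)(C(C)C)[C@H]23 | intermediate
15 | (1R,2S,4R,5S,6S)-2-[(tert-butyldimethylsilyl)oxy]dauc-8-ene-4,6-diol (4β,6α) | O[C@H]2CC(C)=CC[C@@]3(C)[C@@H](O[Si](C)(C)C(C)(C)C)C[C@@](O)(C(C)C)[C@H]23 | intermediate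
16 | (1R,2S,4R,5S,6S,8R,9S)-2-[(tert-butyldimethylsilyl)oxy]-8,9-epoxydaucane-4,6-diol (α-oxirane) | O[C@H]2C[C@@]3(C)O[C@H]3C[C@@]3(C)[C@@H](O[Si](C)(C)C(C)(C)C)C[C@@](O)(C(C)C)[C@H]23 | intermediate
17 | 4-(benzyloxy)-3-methoxybenzoic acid | COc1cc(C(=O)O)ccc1OCc1ccccc1 | starting material
18 | (1R,2S,4R,5S,6S,8R,9S)-2-[(tert-butyldimethylsilyl)oxy]-8,9-epoxy-4-hydroxydaucan-6-yl 4-(benzyloxy)-3-methoxybenzoate | COc1cc(C(=O)O[C@H]2C[C@@]3(C)O[C@H]3C[C@@]3(C)[C@@H](O[Si](C)(C)C(C)(C)C)C[C@@](O)(C(C)C)[C@H]23)ccc1OCc1ccccc1 | intermediate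
19 | (1R,2S,4R,5S,6S,8R,9S)-8,9-epoxy-2,4-dihydroxydaucan-6-yl 4-(benzyloxy)-3-methoxybenzoate | COc1cc(C(=O)O[C@H]2C[C@@]3(C)O[C@H]3C[C@@]3(C)[C@@H](O)C[C@@](O)(C(C)C)[C@H]23)ccc1OCc1ccccc1 | intermediate
20 | (1R,2S,4R,5S,6S,8R,9S)-2-acetoxy-8,9-epoxy-4-hydroxydaucan-6-yl 4-(benzyloxy)-3-methoxybenzoate | COc1cc(C(=O)O[C@H]2C[C@@]3(C)O[C@H]3C[C@@]3(C)[C@@H](OC(C)=O)C[C@@](O)(C(C)C)[C@H]23)ccc1OCc1ccccc1 | intermediate
21 | (1R,2S,4R,5S,6S,8R,9S)-2-acetoxy-8,9-epoxy-4-hydroxydaucan-6-yl 4-hydroxy-3-methoxybenzoate | COc1cc(C(=O)O[C@H]2C[C@@]3(C)O[C@H]3C[C@@]3(C)[C@@H](OC(C)=O)C[C@@](O)(C(C)C)[C@H]23)ccc1O | target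

**Step count and risks**

Total steps: 13. Longest linear sequence: 12 steps (1 to 21 through steps 1–3 and 5–13; step 4 is a one-step side branch).

Steps most likely to fail:

1. Step 5. The enolate may take a proton from the doubly activated α-CH2 of the β,γ-unsaturated aldehyde (with migration of its olefin into conjugation) instead of adding to it, and the metathesis catalyst may lose activity in the salt-containing mixture. Fallback: from 5 and 7, a Mukaiyama aldol addition with BF3·OEt2 (CH2Cl2, −78 °C) would give the free aldol adduct F1 under non-basic conditions. Silylation (TMSCl, imidazole, CH2Cl2) would give diene 10, which would be purified and closed in a separate ring-closing metathesis (second-generation Grubbs catalyst, CH2Cl2, 40 °C), coming back to the route at 11.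

2. Step 6. Enolization of the hindered ketone (followed by β-elimination of the C2 silyloxy group) or hydride transfer from the secondary alkylmetal may outrun addition. Fallback: from 11, prop-1-en-2-ylmagnesium bromide with CeCl3 (THF, −78 °C), then 1 M HCl, would give the isopropenyl carbinol F2. Chemoselective hydrogenation of its 1,1-disubstituted olefin (H2, RhCl(PPh3)3, benzene) would come back to the route at 13.

3. Step 8. External hydride attack on the more open α face may compete with delivery from O4, eroding facial selectivity at C6. Fallback: from 14, reduction with NaBH4 and CeCl3 (MeOH, −78 °C) would deliberately give the 6β-alcohol F3. Mitsunobu esterification with acid 17 (PPh3, DIAD, toluene) would invert C6 to the 6α-ester F4. Epoxidation with mCPBA and NaHCO3 (CH2Cl2, 0 °C) on the α face, anti to the angular methyl, would come back to the route at 18.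

**Further compounds**

F1 | step 5 | (2S,3R,4S)-3-allyl-4-[(tert-butyldimethylsilyl)oxy]-2-(1-hydroxy-3-methylbut-3-enyl)-3-methylcyclopentan-1-one (carbinol epimers) | C[C@]1(CC=C)[C@@H](O[Si](C)(C)C(C)(C)C)CC(=O)[C@@H]1C(O)CC(C)=C
F2 | step 6 | 2α-[(tert-butyldimethylsilyl)oxy]dauca-8,11-diene-4β,6-diol (C6 epimers) | OC2CC(C)=CC[C@@]3(C)[C@@H](O[Si](C)(C)C(C)(C)C)C[C@@](O)(C(C)=C)[C@H]23
F3 | step 8 | (1R,2S,4R,5S,6R)-2-[(tert-butyldimethylsilyl)oxy]dauc-8-ene-4,6-diol (4β,6β) | O[C@@H]2CC(C)=CC[C@@]3(C)[C@@H](O[Si](C)(C)C(C)(C)C)C[C@@](O)(C(C)C)[C@H]23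
F4 | step 8 | (1R,2S,4R,5S,6S)-2-[(tert-butyldimethylsilyl)oxy]-4-hydroxydauc-8-en-6-yl 4-(benzyloxy)-3-methoxybenzoate | COc1cc(C(=O)O[C@H]2CC(C)=CC[C@@]3(C)[C@@H](O[Si](C)(C)C(C)(C)C)C[C@@](O)(C(C)C)[C@H]23)ccc1OCc1ccccc1
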